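Remark on numbering: C1–C8 are the atoms of the 2,7-dioxabicyclo[3.2.1]octan-3-one (C1 acetal carbon, O2, C3 lactone carbonyl, C4, C5, C6, O7, C8), C9 is the ester carbon on C6, C1′–C8a′ are the octahydronaphthalene atoms, and β is the face of ring A that carries the two methyl groups.

Remark on the key-step structures: the (R)-cyclohexenol and the (1S,2R,6S)-bicycloheptanol were checked atom by atom against the target and agree with it (hydroxyl and new methylene on the β face, silyloxymethyl α), so no structure is changed and the tert-butyldimethylsilyl ether is kept.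

## Structural features

The target joins two ring systems through one bond, C8–C2′. One is a bridged acylal, a 2,7-dioxabicyclo[3.2.1]octan-3-one with a methyl ester on C6. The other is a 1,2,5,5-tetramethyl-octahydronaphthalene whose only double bond is C8′=C8a′. Five stereocentres are contiguous (C1′, C2′, C8, C5, C6), C1 follows from the cis bridge, and C4a′ stands alone on the far side of ring A. The acylal is labile to base and nucleophiles, C6–H is α to an ester, and the trisubstituted alkene can slip under acid or on metal surfaces into a tetrasubstituted position, which would erase C1′ or C4a′. The real difficulty is quaternary C2′: it carries a β-methyl cis to the C1′ methyl and the bond to C8, and ring A has no functional group near it in the target. A second difficulty is relaying configuration across the freely rotating C2′–C8 bond. The key step exploits the C1′–C2′ edge of ring A: with C8a′ as a carbinol and C1′=C2′ as an alkene, the hydroxyl steers a methylene onto that edge, and the methylene later becomes the C2′ methyl.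

## Logic of the disconnections

35 to 34: the acylal bond O2–C1 is cut. It is the most fragile bond, so it is made last from a methyl acetal at C1 and a free acid at C3. The bridged bicycle becomes a monocyclic oxolane. The forward step needs an acid mild enough to leave C8′=C8a′ in place; C1 needs no control because the bridge can only close cis.

34 to 32 (through 33): no skeletal bond is cut; the C3 acid is traced back to the vinyl group C4=C3. This leaves an oxolane with only one carbonyl group. The forward hydroboration must choose the monosubstituted alkene over C8′=C8a′, and the oxidation must spare the acetal.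

32 to 28 (through 31, 30, 29): the C6–H bond is the one broken and re-made; C1 returns to a lactone carbonyl and C9 to a primary alcohol. C6 is brought in from the chiral pool with the configuration that the preceding rearrangement needs, and is inverted only once it is α to an ester and C8 is no longer acidic. The gain is a simple all-cis hydroxymethyl lactone. The demand is that no base touches the lactone, where the cis relation of C8 and C5 is the less stable one.

28 to 20 and 24 (through 27, 26, 25): C8–C5 and the acyl bond O7–C1 are cut. C8–C5 links two adjacent stereocentres beside a quaternary carbon, where a sigmatropic shift tolerates crowding and copies the configuration of the partner onto both carbons. The molecule falls into the ring-system acid and a five-carbon chiral fragment. The forward step needs a defined enolate geometry, a chair transition state and bonding anti to the allylic C–O bond.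

24 to 21 (through 23, 22): C4=C5 is cut by olefination logic and the diol is traced to a hexitol. This gives a cheap enantiopure source for C6, C9 and their oxygens. The olefination must be Z-selective.

20 to 16 (through 19, 18, 17): C8–C1 is cut as a one-carbon homologation. C8 stays the carbon that was attached to C2′ from the start. The demand is olefination of a neopentyl aldehyde and enol ether hydrolysis without alkene migration.

16 to 14 (through 15): a carbonyl is added back at C7′ so that ring B can be traced to an annulation. The forward step must remove that oxygen without moving C8′=C8a′.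

14 to 10 and 12 (through 13, 11): C8′=C8a′ and C4a′–C5′ are cut. This removes ring B and the quaternary C5′ in one operation and leaves a monocyclic ketone. The demand is enolisation away from C1′ and control of C4a′, which is the weakest point of the plan.

10 to 8 (through 9): the C1′–CH3 bond is cut and the C2′ methyl is reconnected to C1′ as a cyclopropane. The vicinal methyl pair is thereby traced to one strained ring whose cleavage gives a regiodefined enolate. The demand is selective cleavage of the exocyclic cyclopropane bond and methylation on the β face.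

8 to 6 (through 7): C2′–CH2 and C1′–CH2 are cut, which removes the cyclopropane. One carbinol stereocentre then accounts for C2′ and, through it, C1′. The demand is complete syn delivery of the methylene.

6 to 1 (through 5, 4): C2′–C8 is cut as a hydroxymethyl anion adding to a vinylogous ester, and the carbinol is traced to an enone. The demand is an enantioselective 1,2-reduction.

## Other disconnections considered

Alternative 1: The cut is O7–C6, preceded by C8–C5. The acid (2R,3S)-3-{2-[tert-butyl(diphenyl)silyl]oxyethyl}-2-[(1S,2R,4aS)-1,2,5,5-tetramethyl-1,2,3,4,4a,5,6,7-octahydronaphthalen-2-yl]pent-4-enoic acid A1 would be treated with iodine in acetonitrile without base. Reversible iodonium formation and 5-exo closure of the carboxyl oxygen on C6 should settle on the 4,5-trans iodomethyl lactone A2.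

- In its favour: C6 appears directly with the configuration of the target. Here the alternative is the better of the two, since the chosen plan brings C6 in with the opposite sense and inverts it. One step makes O7–C6 and leaves C9 as a handle. A1 would come from 20 and an achiral allylic alcohol, a cheaper partner than 24.
- Against it: iodine and the HI set free without base meet the electron-rich C8′=C8a′ alkene, which invites iodination or migration. The iodomethyl group needs about three further operations to become the ester. The protected C3 alcohol needs deprotection and oxidation. Because the partner is achiral, the absolute sense at C8 and C5 would rest on the weak facial bias of quaternary C2′, whereas in the chosen plan the dioxolane of 24 dictates it.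
- Comparison: both plans pass through a γ-lactone carrying C8, C5 and C6 and are about equal in step count from the rearranged acid. The alternative is better at C6 and worse at C8/C5. It addresses only the dioxabicycle and would still need the chosen ring A chemistry.

Alternative 2: The cuts are C4a′–C5′ and C8′=C8a′. The kinetic silyl enol ether of the ring A ketone (2S,3R)-3-({[tert-butyl(dimethyl)silyl]oxy}methyl)-2,3-dimethylcyclohexan-1-one A3 would add to 12 under TiCl4, and KOH would close and dehydrate to the enone A4.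

- In its favour: two C–C bonds and the quaternary C5′ from cheap reagents in two flasks.
- Against it: the addition is expected anti to the pseudo-axial C1′ methyl, which is the wrong face for C4a′, so the centre depends on a modest thermodynamic bias. The C7′ carbonyl must later be removed without moving the alkene. As a strategic centre it presupposes A3, the compound that contains the real problem.
- Comparison: the chosen plan uses this same annulation as step 8 (A3 and A4 are 10 and 14), so on ring B the two are equal in structure, mechanism and step count. The difference is that the chosen plan derives C1′ and C2′ from one catalytically set carbinol, whereas a plan centred on the annulation leaves the quaternary centre unsolved.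

Alternative 3: The cut is C4a′–C4′. The aldehyde (3R,4R)-3-({[tert-butyl(dimethyl)silyl]oxy}methyl)-4-(3,3-dimethylcyclohex-1-en-1-yl)-3-methylpentanal A5 would be activated by Me2AlCl and undergo a carbonyl-ene closure to the alcohol A6.

- In its favour: C4a′ would be set inside a cyclic transition state, and the double bond would arrive at C8′=C8a′ with no carbonyl to remove. On both counts it is better than the chosen plan.
- Against it: A5 needs the tertiary C1′ and quaternary C2′ centres built on an open chain, where no ring or directing group biases them. Bond formation at C4a′ is beside quaternary C5′ and hindered. Hydrogen transfer from C1′ would compete and give the tetrasubstituted alkene. The C4′ hydroxyl has to be removed in about two steps.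
- Comparison: the ene route is superior for ring B and inferior for C1′/C2′, where the chosen plan is strongest. The overall step count should be similar or somewhat longer.

Key step: step 4

## Steps

Step 1
Reactants: 1 3-ethoxycyclohex-2-en-1-one
Product: 4 3-(hydroxymethyl)cyclohex-2-en-1-one, via silylmethyl carbinol 2 (not isolated), via enol ether diol 3 (not isolated)
Conditions: (i-PrO)Me2SiCH2MgCl (from (i-PrO)Me2SiCH2Cl, Mg), THF, 0 °C; then KF, KHCO3, 30% H2O2, MeOH/THF, rt; then 1 M HCl, rt
Reagents that add atoms: [dimethyl(propan-2-yloxy)silyl]methylmagnesium chloride CC(C)O[Si](C)(C)C[Mg]Cl; hydrogen peroxide OO; water O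
Why: 1,2-Addition of the silylmethyl Grignard reagent to the vinylogous ester, Tamao oxidation of the C–Si bond while the acid-labile adduct is still basic, then acid-induced loss of the tertiary hydroxyl with hydrolysis of the enol ether (alkoxyenone transposition) should give the 3-substituted enone; oxidising before acidifying avoids protodesilylation of a vinylogous α-silyl ketone.

Step 2
Reactants: 4 3-(hydroxymethyl)cyclohex-2-en-1-one
Product: 5 3-({[tert-butyl(dimethyl)silyl]oxy}methyl)cyclohex-2-en-1-one
Conditions: t-BuMe2SiCl, imidazole, CH2Cl2, rt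
Reagents that add atoms: tert-butyl(chloro)dimethylsilane CC(C)(C)[Si](C)(C)Cl
Why: Standard silylation of a primary allylic alcohol; this ether is expected to survive Et2Zn, Li/NH3, LiN(i-Pr)2, TiCl4 at −78 °C and KOH/MeOH, and is removed on purpose in step 9.

Step 3
Reactants: 5 3-({[tert-butyl(dimethyl)silyl]oxy}methyl)cyclohex-2-en-1-one
Product: 6 (1R)-3-({[tert-butyl(dimethyl)silyl]oxy}methyl)cyclohex-2-en-1-ol
Conditions: (S)-1-methyl-3,3-diphenyltetrahydro-1H,3H-pyrrolo[1,2-c][1,3,2]oxazaborole (10 mol %), catecholborane, toluene, −78 °C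
Reagents that add atoms: none
Why: Corey–Bakshi–Shibata reduction; the ketone should bind the ring boron anti to the alkenyl arm, which acts as the larger group, so hydride reaches the face that gives the (R)-carbinol; catecholborane at −78 °C is the variant suited to enones and does not hydroborate the alkene.

Step 4
Reactants: 6 (1R)-3-({[tert-butyl(dimethyl)silyl]oxy}methyl)cyclohex-2-en-1-ol
Product: 7 (1S,2R,6S)-6-({[tert-butyl(dimethyl)silyl]oxy}methyl)bicyclo[4.1.0]heptan-2-ol
Conditions: Et2Zn, CH2I2, CH2Cl2, −10 → 0 °C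
Reagents that add atoms: diiodomethane ICI
Why: Et2Zn deprotonates 6 to an ethylzinc alkoxide that binds the carbenoid EtZnCH2I formed from Et2Zn and CH2I2, and the methylene passes to the C1′=C2′ alkene through a concerted butterfly-shaped transition state in which C2′–CH2 and C1′–CH2 form together. The closest known reaction type is the hydroxyl-directed Simmons–Smith (Furukawa) cyclopropanation of cyclohex-2-en-1-ols, which is reliably syn-selective. The three-membered ring is closed by this single [2+1] transfer, not by a stepwise exo or endo attack, so no regiochemical choice arises. Both new stereocentres, C1 and C6 of 7 (C1′ and C2′), are controlled by the C2 carbinol: zinc sits on the oxygen, so the methylene can only reach the face that carries it, which makes the ring cis and turns (2R) into (1S,6S). The selectivity that matters is facial and it is secured by the allylic alkoxide; the silyloxymethyl group lies in the alkene plane and a silyl ether is a poor zinc ligand, so it neither blocks nor competes. The substrate has one alkene, and this electron-rich trisubstituted double bond should react at 0 °C before Lewis-acidic zinc iodide can ionise the cyclopropylcarbinol. Of the two bonds made, C2′–CH2 becomes the β-methyl of the quaternary centre and C1′–CH2 is cut again in step 6.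

Step 5
Reactants: 7 (1S,2R,6S)-6-({[tert-butyl(dimethyl)silyl]oxy}methyl)bicyclo[4.1.0]heptan-2-ol
Product: 8 (1S,6S)-6-({[tert-butyl(dimethyl)silyl]oxy}methyl)bicyclo[4.1.0]heptan-2-one
Conditions: Dess–Martin periodinane, NaHCO3, CH2Cl2, rt
Reagents that add atoms: none
Why: Buffered periodinane oxidation of a secondary alcohol avoids the acid that would open a cyclopropylcarbinyl system; the carbinol centre has done its work and C1/C6 are untouched.

Step 6
Reactants: 8 (1S,6S)-6-({[tert-butyl(dimethyl)silyl]oxy}methyl)bicyclo[4.1.0]heptan-2-one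
Product: 10 (2S,3R)-3-({[tert-butyl(dimethyl)silyl]oxy}methyl)-2,3-dimethylcyclohexan-1-one, via lithium enolate 9 (not isolated)
Conditions: Li, NH3(l)/THF, −78 °C; then MeI, −78 → −33 °C
Reagents that add atoms: iodomethane CI
Why: Dissolving-metal reduction of a cyclopropyl ketone cleaves the exocyclic bond C1′–CH2 that overlaps with the carbonyl π system (the ring bond C1′–C2′ is nearly orthogonal), ammonia protonates the primary carbanion to the C2′ methyl, and the regiodefined enolate 9 is methylated at C1′; attack anti to the larger silyloxymethyl group is expected, which places the new methyl cis to the C2′ methyl.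

Step 7
Reactants: 10 (2S,3R)-3-({[tert-butyl(dimethyl)silyl]oxy}methyl)-2,3-dimethylcyclohexan-1-one
Product: 11 {[(5R,6S)-5-({[tert-butyl(dimethyl)silyl]oxy}methyl)-5,6-dimethylcyclohex-1-en-1-yl]oxy}(trimethyl)silane
Conditions: LiN(i-Pr)2, THF, −78 °C; Me3SiCl, Et3N, −78 → 0 °C
Reagents that add atoms: chlorotrimethylsilane C[Si](C)(C)Cl
Why: Kinetic deprotonation should occur at the unhindered C4a′ methylene and not at the tertiary C1′–H beside quaternary C2′, so O-silylation gives the less substituted silyl enol ether and C1′ keeps its configuration.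

Step 8
Reactants: 11 {[(5R,6S)-5-({[tert-butyl(dimethyl)silyl]oxy}methyl)-5,6-dimethylcyclohex-1-en-1-yl]oxy}(trimethyl)silane; 12 mesityl oxide
Product: 14 (4aS,7R,8R)-7-({[tert-butyl(dimethyl)silyl]oxy}methyl)-4,4,7,8-tetramethyl-4,4a,5,6,7,8-hexahydronaphthalen-2(3H)-one, via diketone 13 (not isolated)
Conditions: TiCl4, CH2Cl2, −78 °C; then KOH, MeOH, 0 °C → rt
Reagents that add atoms: none
Why: Mukaiyama–Michael addition joins C4a′ to the β-carbon of 12 and makes quaternary C5′, and an intramolecular aldol condensation (Robinson-type closure) of the methyl ketone onto C8a′ then forms C8′=C8a′; the kinetic addition is expected anti to the pseudo-axial C1′ methyl, so C4a′ is set only when KOH equilibrates 13 towards the ketone with both α-substituents equatorial before closure, a modest bias that may require separation and recycling of the C4a′ epimer.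

Step 9
Reactants: 14 (4aS,7R,8R)-7-({[tert-butyl(dimethyl)silyl]oxy}methyl)-4,4,7,8-tetramethyl-4,4a,5,6,7,8-hexahydronaphthalen-2(3H)-one
Product: 15 1,3-dithiolane (ethane-1,2-diyl dithioketal) of (4aS,7R,8R)-7-(hydroxymethyl)-4,4,7,8-tetramethyl-4,4a,5,6,7,8-hexahydronaphthalen-2(3H)-one
Conditions: HSCH2CH2SH, BF3·OEt2, MeOH, rt
Reagents that add atoms: ethane-1,2-dithiol SCCS
Why: Lewis-acid thioketalisation of a conjugated ketone keeps the double bond at C8′=C8a′ (unlike oxygen ketals), and the same acidic methanol solvolyses the primary silyl ether, which is no longer needed; no base is present, so C4a′ and C1′ are not equilibrated.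

Step 10
Reactants: 15 1,3-dithiolane of (4aS,7R,8R)-7-(hydroxymethyl)-4,4,7,8-tetramethyl-4,4a,5,6,7,8-hexahydronaphthalen-2(3H)-one
Product: 16 [(1R,2R,4aS)-1,2,5,5-tetramethyl-1,2,3,4,4a,5,6,7-octahydronaphthalen-2-yl]methanol
Conditions: Raney Ni (skeletal Ni, W-2 grade, acetone-deactivated), EtOH, reflux
Reagents that add atoms: none
Why: Hydrogenolytic desulfurisation of an allylic dithioketal on nickel is the classical way to take a conjugated carbonyl down to CH2 while leaving the alkene where it is; the hindered trisubstituted double bond should resist saturation on deactivated nickel.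

Step 11
Reactants: 16 [(1R,2R,4aS)-1,2,5,5-tetramethyl-1,2,3,4,4a,5,6,7-octahydronaphthalen-2-yl]methanol
Product: 17 (1R,2R,4aS)-1,2,5,5-tetramethyl-1,2,3,4,4a,5,6,7-octahydronaphthalene-2-carbaldehyde
Conditions: Dess–Martin periodinane, NaHCO3, CH2Cl2, rt
Reagents that add atoms: none
Why: Oxidation of a neopentyl primary alcohol to an aldehyde that has no α-hydrogen, so nothing can epimerise.

Step 12
Reactants: 17 (1R,2R,4aS)-1,2,5,5-tetramethyl-1,2,3,4,4a,5,6,7-octahydronaphthalene-2-carbaldehyde
Product: 18 (1S,2R,4aS)-2-(2-methoxyethenyl)-1,2,5,5-tetramethyl-1,2,3,4,4a,5,6,7-octahydronaphthalene (E/Z mixture)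
Conditions: Ph3P(CH2OMe)Cl, KN(SiMe3)2, THF, 0 °C → rt
Reagents that add atoms: (methoxymethyl)triphenylphosphonium chloride [Cl-].COC[P+](c1ccccc1)(c1ccccc1)c1ccccc1
Why: Wittig methoxymethylenation; the small, reactive ylide is the usual choice for aldehydes on quaternary carbon, and the enol ether geometry is irrelevant because it is hydrolysed next.

Step 13
Reactants: 18 (1S,2R,4aS)-2-(2-methoxyethenyl)-1,2,5,5-tetramethyl-1,2,3,4,4a,5,6,7-octahydronaphthalene
Product: 19 [(1S,2S,4aS)-1,2,5,5-tetramethyl-1,2,3,4,4a,5,6,7-octahydronaphthalen-2-yl]acetaldehyde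
Conditions: 1 M HCl, THF, rt
Reagents that add atoms: water O
Why: Enol ether hydrolysis; the enol ether is protonated far more readily than the trisubstituted ring alkene, so dilute acid at room temperature should not move C8′=C8a′ (the descriptor at C2′ changes only because the priorities change).

Step 14
Reactants: 19 [(1S,2S,4aS)-1,2,5,5-tetramethyl-1,2,3,4,4a,5,6,7-octahydronaphthalen-2-yl]acetaldehyde
Product: 20 [(1S,2S,4aS)-1,2,5,5-tetramethyl-1,2,3,4,4a,5,6,7-octahydronaphthalen-2-yl]acetic acid
Conditions: NaClO2, NaH2PO4, 2-methylbut-2-ene, t-BuOH/H2O, rt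
Reagents that add atoms: sodium chlorite [Na+].[O-]Cl=O
Why: Pinnick oxidation; the alkene scavenger consumes hypochlorous acid so the ring alkene is not chlorinated.

Step 15
Reactants: 21 1,2:5,6-di-O-isopropylidene-D-mannitol
Product: 23 methyl (2Z)-3-[(4S)-2,2-dimethyl-1,3-dioxolan-4-yl]prop-2-enoate, via glyceraldehyde acetonide 22 (not isolated)
Conditions: NaIO4, aq. NaHCO3, CH2Cl2, rt; then Ph3P=CHCO2Me, MeOH, 0 °C
Reagents that add atoms: methyl (triphenylphosphoranylidene)acetate COC(=O)C=P(c1ccccc1)(c1ccccc1)c1ccccc1
Why: Glycol cleavage gives two molecules of the configurationally labile aldehyde 22, which is olefinated at once; Wittig reaction of a stabilised ylide with an α-alkoxy aldehyde in methanol is known to favour the Z-enoate, and the minor E isomer is removed by chromatography.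

Step 16
Reactants: 23 methyl (2Z)-3-[(4S)-2,2-dimethyl-1,3-dioxolan-4-yl]prop-2-enoate
Product: 24 (2Z)-3-[(4S)-2,2-dimethyl-1,3-dioxolan-4-yl]prop-2-en-1-ol
Conditions: i-Bu2AlH, CH2Cl2, −78 °C
Reagents that add atoms: none
Why: 1,2-Reduction of an enoate to the allylic alcohol with retention of the Z geometry and of the dioxolane stereocentre.

Step 17
Reactants: 20 [(1S,2S,4aS)-1,2,5,5-tetramethyl-1,2,3,4,4a,5,6,7-octahydronaphthalen-2-yl]acetic acid; 24 (2Z)-3-[(4S)-2,2-dimethyl-1,3-dioxolan-4-yl]prop-2-en-1-ol
Product: 25 (2Z)-3-[(4S)-2,2-dimethyl-1,3-dioxolan-4-yl]prop-2-en-1-yl [(1S,2S,4aS)-1,2,5,5-tetramethyl-1,2,3,4,4a,5,6,7-octahydronaphthalen-2-yl]acetate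
Conditions: N,N′-dicyclohexylcarbodiimide, 4-(dimethylamino)pyridine (cat.), CH2Cl2, 0 °C → rt
Reagents that add atoms: none
Why: Steglich esterification; the union with enantiopure 24 also turns any minor enantiomer left from step 3 into a diastereomer that can be removed.

Step 18
Reactants: 25 (2Z)-3-[(4S)-2,2-dimethyl-1,3-dioxolan-4-yl]prop-2-en-1-yl [(1S,2S,4aS)-1,2,5,5-tetramethyl-1,2,3,4,4a,5,6,7-octahydronaphthalen-2-yl]acetate
Product: 28 (3R,4R,5S)-4-ethenyl-5-(hydroxymethyl)-3-[(1S,2R,4aS)-1,2,5,5-tetramethyl-1,2,3,4,4a,5,6,7-octahydronaphthalen-2-yl]oxolan-2-one, via silyl ketene acetal 26 (not isolated), via rearranged acid 27 (not isolated)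
Conditions: LiN(i-Pr)2, THF, −78 °C; Me3SiCl, Et3N, −78 → 60 °C; then 1 M HCl, THF, rt
Reagents that add atoms: none
Why: Ireland–Claisen rearrangement: kinetic enolisation in THF should give the ketene acetal with the ring system cis to the allyloxy oxygen, and a chair transition state with the Z-allyl unit then joins C8 to C5 with the relative configuration of the target, while bonding anti to the dioxolane C–O bond (C6–H eclipsing the Z-alkene) fixes the absolute sense at both centres independently of C2′; aqueous acid then frees the acid, removes the acetonide and closes the five-membered lactone on the secondary hydroxyl.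

Step 19
Reactants: 28 (3R,4R,5S)-4-ethenyl-5-(hydroxymethyl)-3-[(1S,2R,4aS)-1,2,5,5-tetramethyl-1,2,3,4,4a,5,6,7-octahydronaphthalen-2-yl]oxolan-2-one
Product: 29 (2S,3R,4R)-3-ethenyl-5-oxo-4-[(1S,2R,4aS)-1,2,5,5-tetramethyl-1,2,3,4,4a,5,6,7-octahydronaphthalen-2-yl]oxolane-2-carboxylic acid
Conditions: 2,2,6,6-tetramethylpiperidin-1-oxyl (cat.), PhI(OAc)2, MeCN/H2O, rt
Reagents that add atoms: water O
Why: Oxoammonium oxidation of a primary alcohol through the aldehyde hydrate to the acid, as used for uronic acids; the medium is weakly acidic, so the base-sensitive cis relation at C8 is not disturbed.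

Step 20
Reactants: 29 (2S,3R,4R)-3-ethenyl-5-oxo-4-[(1S,2R,4aS)-1,2,5,5-tetramethyl-1,2,3,4,4a,5,6,7-octahydronaphthalen-2-yl]oxolane-2-carboxylic acid
Product: 30 (2S,3R,4R)-3-ethenyl-5-hydroxy-4-[(1S,2R,4aS)-1,2,5,5-tetramethyl-1,2,3,4,4a,5,6,7-octahydronaphthalen-2-yl]oxolane-2-carboxylic acid (both anomers)
Conditions: i-Bu2AlH (3 equiv), CH2Cl2, −78 °C
Reagents that add atoms: none
Why: The first equivalent turns the acid into an aluminium carboxylate that is inert at −78 °C, and the lactone is reduced to a stable aluminium hemiacetal that gives the lactol on work-up; with C9 already a carboxyl only O7 can close onto C1, so no six-membered lactol can form.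

Step 21
Reactants: 30 (2S,3R,4R)-3-ethenyl-5-hydroxy-4-[(1S,2R,4aS)-1,2,5,5-tetramethyl-1,2,3,4,4a,5,6,7-octahydronaphthalen-2-yl]oxolane-2-carboxylic acid
Product: 32 methyl (2R,3R,4R)-3-ethenyl-5-methoxy-4-[(1S,2R,4aS)-1,2,5,5-tetramethyl-1,2,3,4,4a,5,6,7-octahydronaphthalen-2-yl]oxolane-2-carboxylate (both anomers), via cis ester acetal 31 (not isolated)
Conditions: HCl (cat.), MeOH, rt; then NaOMe, MeOH, rt
Reagents that add atoms: methanol CO
Why: Acidic methanol esterifies the acid and converts the lactol into its methyl acetal in one operation; methoxide then epimerises C6, the only acidic stereocentre now that C8 sits next to an acetal carbon, and the ester should settle trans to the C5 vinyl group, which is the configuration of the target.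

Step 22
Reactants: 32 methyl (2R,3R,4R)-3-ethenyl-5-methoxy-4-[(1S,2R,4aS)-1,2,5,5-tetramethyl-1,2,3,4,4a,5,6,7-octahydronaphthalen-2-yl]oxolane-2-carboxylate
Product: 33 methyl (2R,3R,4R)-3-(2-hydroxyethyl)-5-methoxy-4-[(1S,2R,4aS)-1,2,5,5-tetramethyl-1,2,3,4,4a,5,6,7-octahydronaphthalen-2-yl]oxolane-2-carboxylate
Conditions: 9-borabicyclo[3.3.1]nonane, THF, 0 °C → rt; then 30% H2O2, aq. NaOAc, 0 °C → rt
Reagents that add atoms: hydrogen peroxide OO
Why: Anti-Markovnikov hydroboration–oxidation; the bulky borane should take the monosubstituted vinyl group and leave the hindered trisubstituted ring alkene and the ester, and the buffered oxidation spares the ester (C6 is already in its stable configuration).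

Step 23
Reactants: 33 methyl (2R,3R,4R)-3-(2-hydroxyethyl)-5-methoxy-4-[(1S,2R,4aS)-1,2,5,5-tetramethyl-1,2,3,4,4a,5,6,7-octahydronaphthalen-2-yl]oxolane-2-carboxylate
Product: 34 [(2R,3R,4R)-5-methoxy-2-(methoxycarbonyl)-4-[(1S,2R,4aS)-1,2,5,5-tetramethyl-1,2,3,4,4a,5,6,7-octahydronaphthalen-2-yl]oxolan-3-yl]acetic acid
Conditions: Pr4N[RuO4] (10 mol %), N-methylmorpholine N-oxide monohydrate, MeCN, rt
Reagents that add atoms: water O
Why: Perruthenate oxidation in the presence of the hydrated N-oxide carries a primary alcohol through the aldehyde hydrate to the acid under neutral conditions, which keeps the acid-labile methyl acetal intact and does not touch the alkene.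

Step 24
Reactants: 34 [(2R,3R,4R)-5-methoxy-2-(methoxycarbonyl)-4-[(1S,2R,4aS)-1,2,5,5-tetramethyl-1,2,3,4,4a,5,6,7-octahydronaphthalen-2-yl]oxolan-3-yl]acetic acid
Product: 35 methyl (1S,5R,6R,8R)-3-oxo-8-[(1S,2R,4aS)-1,2,5,5-tetramethyl-1,2,3,4,4a,5,6,7-octahydronaphthalen-2-yl]-2,7-dioxabicyclo[3.2.1]octane-6-carboxylate
Conditions: BF3·OEt2, CH2Cl2, −40 → 0 °C
Reagents that add atoms: none
Why: Lewis-acid ionisation of the methyl acetal gives an oxocarbenium ion at C1 that is captured by the C3 carboxylic acid on C5 (intramolecular acylal formation, a glycosylation-type lactonisation); only the cis bridge is geometrically possible, so C1 is set by C5, and the ester on C6 points away from the new bridge.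

## Compound list

1 | 3-ethoxycyclohex-2-en-1-one | CCOC1=CC(=O)CCC1 | starting material
2 | 1-{[dimethyl(propan-2-yloxy)silyl]methyl}-3-ethoxycyclohex-2-en-1-ol (racemic, present as its magnesium alkoxide) | CCOC1=CC(O)(C[Si](C)(C)OC(C)C)CCC1 | intermediate
3 | 3-ethoxy-1-(hydroxymethyl)cyclohex-2-en-1-ol (racemic) | CCOC1=CC(O)(CO)CCC1 | intermediate
4 | 3-(hydroxymethyl)cyclohex-2-en-1-one | O=C1C=C(CO)CCC1 | intermediate
5 | 3-({[tert-butyl(dimethyl)silyl]oxy}methyl)cyclohex-2-en-1-one | O=C1C=C(CO[Si](C)(C)C(C)(C)C)CCC1 | intermediate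
6 | (1R)-3-({[tert-butyl(dimethyl)silyl]oxy}methyl)cyclohex-2-en-1-ol | O[C@H]1C=C(CO[Si](C)(C)C(C)(C)C)CCC1 | intermediate
7 | (1S,2R,6S)-6-({[tert-butyl(dimethyl)silyl]oxy}methyl)bicyclo[4.1.0]heptan-2-ol | O[C@H]1[C@H]2C[C@@]2(CO[Si](C)(C)C(C)(C)C)CCC1 | intermediate
8 | (1S,6S)-6-({[tert-butyl(dimethyl)silyl]oxy}methyl)bicyclo[4.1.0]heptan-2-one | O=C1[C@H]2C[C@@]2(CO[Si](C)(C)C(C)(C)C)CCC1 | intermediate
9 | lithium (3R)-3-({[tert-butyl(dimethyl)silyl]oxy}methyl)-3-methylcyclohex-1-en-1-olate | [Li]OC1=C[C@](C)(CO[Si](C)(C)C(C)(C)C)CCC1 | intermediate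
10 | (2S,3R)-3-({[tert-butyl(dimethyl)silyl]oxy}methyl)-2,3-dimethylcyclohexan-1-one | C[C@@H]1C(=O)CCC[C@@]1(C)CO[Si](C)(C)C(C)(C)C | intermediate
11 | {[(5R,6S)-5-({[tert-butyl(dimethyl)silyl]oxy}methyl)-5,6-dimethylcyclohex-1-en-1-yl]oxy}(trimethyl)silane | C[C@@H]1C(O[Si](C)(C)C)=CCC[C@@]1(C)CO[Si](C)(C)C(C)(C)C | intermediate
12 | mesityl oxide (4-methylpent-3-en-2-one) | CC(=O)C=C(C)C | starting material
13 | (2S,3R,6S)-3-({[tert-butyl(dimethyl)silyl]oxy}methyl)-2,3-dimethyl-6-(2-methyl-4-oxopentan-2-yl)cyclohexan-1-one | C[C@@H]1C(=O)[C@H](C(C)(C)CC(C)=O)CC[C@@]1(C)CO[Si](C)(C)C(C)(C)C | intermediate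
14 | (4aS,7R,8R)-7-({[tert-butyl(dimethyl)silyl]oxy}methyl)-4,4,7,8-tetramethyl-4,4a,5,6,7,8-hexahydronaphthalen-2(3H)-one | CC(C)(C)[Si](C)(C)OC[C@]1(C)CC[C@@H]2C(=CC(=O)CC2(C)C)[C@H]1C | intermediate
15 | 1,3-dithiolane (ethane-1,2-diyl dithioketal) of (4aS,7R,8R)-7-(hydroxymethyl)-4,4,7,8-tetramethyl-4,4a,5,6,7,8-hexahydronaphthalen-2(3H)-one | OC[C@]1(C)CC[C@@H]2C(=CC3(SCCS3)CC2(C)C)[C@H]1C | intermediate
16 | [(1R,2R,4aS)-1,2,5,5-tetramethyl-1,2,3,4,4a,5,6,7-octahydronaphthalen-2-yl]methanol | OC[C@]1(C)CC[C@@H]2C(=CCCC2(C)C)[C@H]1C | intermediate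
17 | (1R,2R,4aS)-1,2,5,5-tetramethyl-1,2,3,4,4a,5,6,7-octahydronaphthalene-2-carbaldehyde | O=C[C@]1(C)CC[C@@H]2C(=CCCC2(C)C)[C@H]1C | intermediate
18 | (1S,2R,4aS)-2-(2-methoxyethenyl)-1,2,5,5-tetramethyl-1,2,3,4,4a,5,6,7-octahydronaphthalene (E/Z mixture) | COC=C[C@]1(C)CC[C@@H]2C(=CCCC2(C)C)[C@H]1C | intermediate
19 | [(1S,2S,4aS)-1,2,5,5-tetramethyl-1,2,3,4,4a,5,6,7-octahydronaphthalen-2-yl]acetaldehyde | O=CC[C@]1(C)CC[C@@H]2C(=CCCC2(C)C)[C@H]1C | intermediate
20 | [(1S,2S,4aS)-1,2,5,5-tetramethyl-1,2,3,4,4a,5,6,7-octahydronaphthalen-2-yl]acetic acid | OC(=O)C[C@]1(C)CC[C@@H]2C(=CCCC2(C)C)[C@H]1C | intermediate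
21 | 1,2:5,6-di-O-isopropylidene-D-mannitol | CC1(C)OC[C@@H](O1)[C@@H](O)[C@H](O)[C@H]1COC(C)(C)O1 | starting material
22 | (4R)-2,2-dimethyl-1,3-dioxolane-4-carbaldehyde | CC1(C)OC[C@@H](O1)C=O | intermediate
23 | methyl (2Z)-3-[(4S)-2,2-dimethyl-1,3-dioxolan-4-yl]prop-2-enoate | CC1(C)OC[C@@H](O1)/C=C\C(=O)OC | intermediate
24 | (2Z)-3-[(4S)-2,2-dimethyl-1,3-dioxolan-4-yl]prop-2-en-1-ol | CC1(C)OC[C@@H](O1)/C=C\CO | intermediate
25 | (2Z)-3-[(4S)-2,2-dimethyl-1,3-dioxolan-4-yl]prop-2-en-1-yl [(1S,2S,4aS)-1,2,5,5-tetramethyl-1,2,3,4,4a,5,6,7-octahydronaphthalen-2-yl]acetate | CC1(C)OC[C@@H](O1)/C=C\COC(=O)C[C@]1(C)CC[C@@H]2C(=CCCC2(C)C)[C@H]1C | intermediate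
26 | (E)-trimethylsilyl ketene acetal of 25 (ring system on C8 cis to the allyloxy oxygen, trans to the silyloxy group) | C[Si](C)(C)O/C(OC/C=C\[C@H]1COC(C)(C)O1)=C/[C@]2(C)CC[C@@H]3C(=CCCC3(C)C)[C@H]2C | intermediate
27 | (2R,3R)-3-[(4S)-2,2-dimethyl-1,3-dioxolan-4-yl]-2-[(1S,2R,4aS)-1,2,5,5-tetramethyl-1,2,3,4,4a,5,6,7-octahydronaphthalen-2-yl]pent-4-enoic acid | OC(=O)[C@H]([C@@H](C=C)[C@H]1COC(C)(C)O1)[C@]2(C)CC[C@@H]3C(=CCCC3(C)C)[C@H]2C | intermediate
28 | (3R,4R,5S)-4-ethenyl-5-(hydroxymethyl)-3-[(1S,2R,4aS)-1,2,5,5-tetramethyl-1,2,3,4,4a,5,6,7-octahydronaphthalen-2-yl]oxolan-2-one | O=C1O[C@H](CO)[C@H](C=C)[C@@H]1[C@]2(C)CC[C@@H]3C(=CCCC3(C)C)[C@H]2C | intermediate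
29 | (2S,3R,4R)-3-ethenyl-5-oxo-4-[(1S,2R,4aS)-1,2,5,5-tetramethyl-1,2,3,4,4a,5,6,7-octahydronaphthalen-2-yl]oxolane-2-carboxylic acid | O=C1O[C@H](C(=O)O)[C@H](C=C)[C@@H]1[C@]2(C)CC[C@@H]3C(=CCCC3(C)C)[C@H]2C | intermediate
30 | (2S,3R,4R)-3-ethenyl-5-hydroxy-4-[(1S,2R,4aS)-1,2,5,5-tetramethyl-1,2,3,4,4a,5,6,7-octahydronaphthalen-2-yl]oxolane-2-carboxylic acid (both anomers) | OC1O[C@H](C(=O)O)[C@H](C=C)[C@@H]1[C@]2(C)CC[C@@H]3C(=CCCC3(C)C)[C@H]2C | intermediate
31 | methyl (2S,3R,4R)-3-ethenyl-5-methoxy-4-[(1S,2R,4aS)-1,2,5,5-tetramethyl-1,2,3,4,4a,5,6,7-octahydronaphthalen-2-yl]oxolane-2-carboxylate (both anomers) | COC1O[C@H](C(=O)OC)[C@H](C=C)[C@@H]1[C@]2(C)CC[C@@H]3C(=CCCC3(C)C)[C@H]2C | intermediate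
32 | methyl (2R,3R,4R)-3-ethenyl-5-methoxy-4-[(1S,2R,4aS)-1,2,5,5-tetramethyl-1,2,3,4,4a,5,6,7-octahydronaphthalen-2-yl]oxolane-2-carboxylate (both anomers) | COC1O[C@@H](C(=O)OC)[C@H](C=C)[C@@H]1[C@]2(C)CC[C@@H]3C(=CCCC3(C)C)[C@H]2C | intermediate
33 | methyl (2R,3R,4R)-3-(2-hydroxyethyl)-5-methoxy-4-[(1S,2R,4aS)-1,2,5,5-tetramethyl-1,2,3,4,4a,5,6,7-octahydronaphthalen-2-yl]oxolane-2-carboxylate (both anomers) | COC1O[C@@H](C(=O)OC)[C@H](CCO)[C@@H]1[C@]2(C)CC[C@@H]3C(=CCCC3(C)C)[C@H]2C | intermediate
34 | [(2R,3R,4R)-5-methoxy-2-(methoxycarbonyl)-4-[(1S,2R,4aS)-1,2,5,5-tetramethyl-1,2,3,4,4a,5,6,7-octahydronaphthalen-2-yl]oxolan-3-yl]acetic acid (both anomers) | COC1O[C@@H](C(=O)OC)[C@H](CC(=O)O)[C@@H]1[C@]2(C)CC[C@@H]3C(=CCCC3(C)C)[C@H]2C | intermediate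
35 | methyl (1S,5R,6R,8R)-3-oxo-8-[(1S,2R,4aS)-1,2,5,5-tetramethyl-1,2,3,4,4a,5,6,7-octahydronaphthalen-2-yl]-2,7-dioxabicyclo[3.2.1]octane-6-carboxylate | COC(=O)[C@@H]1O[C@H]2OC(=O)C[C@@H]1[C@@H]2[C@]1(C)CC[C@@H]2C(=CCCC2(C)C)[C@H]1C | target

## Step count and least certain steps

Total: 24 steps. Longest linear sequence: 22 steps (steps 1–14 and 17–24, from 1 to 35); steps 15 and 16 form the side branch to 24.

Step 4 (key step). The most likely failure is not the facial sense but incomplete methylene transfer together with Lewis-acid opening of the cyclopropylcarbinol by zinc iodide on prolonged reaction. In addition, the step copies whatever enantiomeric purity step 3 delivered, because the carbinol is its only source of chirality. The fallback builds the quaternary centre by catalytic asymmetric conjugate addition instead. It sets out from 5: Me3Al with Cu(O2CC4H3S) and (S)-1,1′-binaphthyl-2,2′-diyl N,N-bis[(S)-1-phenylethyl]phosphoramidite in Et2O at −30 °C should add methyl to C2′ and leave the dimethylaluminium enolate F1. This is converted with MeLi into the lithium aluminate and methylated with MeI under the same facial argument as in step 6. The fallback comes back to the route at 10. The ligand antipode is chosen to give the (3R) centre.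

Step 6. Methylation on the wrong face of 9 is the main danger, because the methyl and silyloxymethyl groups on C2′ differ only moderately in size and neither C1′ epimer is clearly preferred thermodynamically. Proton exchange by lithium amide can also lead to over-methylation. The fallback sets the C1′ centre by a hydroxyl-directed hydrogenation. It sets out from 9 (generated from 8 as before): trapping with dimethyl(methylidene)ammonium iodide gives the Mannich base F2; quaternisation with MeI and elimination with NaHCO3 give the 2-methylidene ketone F3; Bu4NF frees the alcohol F4; [Ir(cod)(PCy3)(py)]PF6 under H2 in CH2Cl2 should deliver hydrogen to C1′ from the α face, where the hydroxymethyl group holds the metal, to give the hydroxy ketone F5; silylation as in step 2 returns to the route at 10.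

Step 8. Loss of control at C4a′ is likely: the Michael addition should occur anti to the C1′ methyl, which is the wrong face, the base-mediated correction in 13 rests on a small energy difference, and the enone 14 can re-equilibrate at C4a′ through its dienolate. The fallback erases and resets the centre. It sets out from 14 (any C4a′ mixture): chloranil in refluxing t-BuOH dehydrogenates to the linear dienone F6 (C4′=C4a′ is the only δ-position with hydrogen); Bu4NF gives the dienone alcohol F7; directed hydrogenation with [Ir(cod)(PCy3)(py)]PF6 and H2 should reduce the γ,δ-double bond from the α face to the hydroxy enone F8 with H-4a′ α; F8 is thioketalised under the conditions of step 9 and the fallback returns to the route at 15.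

Step 10. Migration of C8′=C8a′ into a tetrasubstituted position on the nickel surface, or partial saturation, would destroy C1′ or C4a′. The fallback removes the oxygen through a π-allyl intermediate. It sets out from 14: NaBH4 with CeCl3·7H2O in MeOH gives the allylic alcohol F9; Ac2O, pyridine and 4-(dimethylamino)pyridine give the acetate F10; Pd(PPh3)4 with LiBHEt3 in THF should deliver hydride to the less hindered allyl terminus C7′ and give the silyl ether F11 with the alkene unmoved; Bu4NF returns to the route at 16.

Step 18. With the ring system and the dioxolane both pseudo-axial in the chair, a boat-like transition state may compete and erode the C8/C5 relation; enolisation beside quaternary C2′ may also be slow. The facial choice at C5 is the better-founded part. The fallback sets C8 by kinetic protonation. It sets out from 25: the rearrangement and acid treatment are run as in step 18, and the C8-epimeric lactone F12 that a boat pathway would give is deprotonated with LiN(i-Pr)2 (2.2 equiv, alkoxide and enolate) in THF at −78 °C and quenched with 2,6-di-tert-butylphenol. The proton should enter on the face away from the C5 vinyl and C6 hydroxymethyl groups, and the fallback returns to the route at 28. A wrong facial choice at C5 could not be repaired in this way.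

Step 24. Acid-induced migration of C8′=C8a′ and an unfavourable balance between the acylal and the methyl acetal (methanol stays in the flask) are the two ways this can fail. The fallback closes the ring by activating the acid. It sets out from 34: aqueous AcOH in THF at 40 °C hydrolyses the acetal to the lactol acid F13, and N,N′-dicyclohexylcarbodiimide with 4-(dimethylamino)pyridine in CH2Cl2 should acylate the lactol hydroxyl intramolecularly under near-neutral conditions, returning to the route at 35.

## Further compounds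

F1 | step 4 | dimethylaluminium (3R)-3-({[tert-butyl(dimethyl)silyl]oxy}methyl)-3-methylcyclohex-1-en-1-olate | C[Al](C)OC1=C[C@](C)(CO[Si](C)(C)C(C)(C)C)CCC1
F2 | step 6 | (3R)-3-({[tert-butyl(dimethyl)silyl]oxy}methyl)-2-[(dimethylamino)methyl]-3-methylcyclohexan-1-one (C2 epimers) | CN(C)CC1C(=O)CCC[C@@]1(C)CO[Si](C)(C)C(C)(C)C
F3 | step 6 | (3R)-3-({[tert-butyl(dimethyl)silyl]oxy}methyl)-3-methyl-2-methylidenecyclohexan-1-one | C=C1C(=O)CCC[C@@]1(C)CO[Si](C)(C)C(C)(C)C
F4 | step 6 | (3R)-3-(hydroxymethyl)-3-methyl-2-methylidenecyclohexan-1-one | C=C1C(=O)CCC[C@@]1(C)CO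
F5 | step 6 | (2S,3R)-3-(hydroxymethyl)-2,3-dimethylcyclohexan-1-one | C[C@@H]1C(=O)CCC[C@@]1(C)CO
F6 | step 8 | (7R,8R)-7-({[tert-butyl(dimethyl)silyl]oxy}methyl)-4,4,7,8-tetramethyl-4,6,7,8-tetrahydronaphthalen-2(3H)-one | CC(C)(C)[Si](C)(C)OC[C@]1(C)CC=C2C(=CC(=O)CC2(C)C)[C@H]1C
F7 | step 8 | (7R,8R)-7-(hydroxymethyl)-4,4,7,8-tetramethyl-4,6,7,8-tetrahydronaphthalen-2(3H)-one | OC[C@]1(C)CC=C2C(=CC(=O)CC2(C)C)[C@H]1C
F8 | step 8 | (4aS,7R,8R)-7-(hydroxymethyl)-4,4,7,8-tetramethyl-4,4a,5,6,7,8-hexahydronaphthalen-2(3H)-one | OC[C@]1(C)CC[C@@H]2C(=CC(=O)CC2(C)C)[C@H]1C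
F9 | step 10 | (4aS,7R,8R)-7-({[tert-butyl(dimethyl)silyl]oxy}methyl)-4,4,7,8-tetramethyl-2,3,4,4a,5,6,7,8-octahydronaphthalen-2-ol (C2 epimers) | CC(C)(C)[Si](C)(C)OC[C@]1(C)CC[C@@H]2C(=CC(O)CC2(C)C)[C@H]1C
F10 | step 10 | (4aS,7R,8R)-7-({[tert-butyl(dimethyl)silyl]oxy}methyl)-4,4,7,8-tetramethyl-2,3,4,4a,5,6,7,8-octahydronaphthalen-2-yl acetate (C2 epimers) | CC(C)(C)[Si](C)(C)OC[C@]1(C)CC[C@@H]2C(=CC(OC(C)=O)CC2(C)C)[C@H]1C
F11 | step 10 | tert-butyl(dimethyl){[(1R,2R,4aS)-1,2,5,5-tetramethyl-1,2,3,4,4a,5,6,7-octahydronaphthalen-2-yl]methoxy}silane | CC(C)(C)[Si](C)(C)OC[C@]1(C)CC[C@@H]2C(=CCCC2(C)C)[C@H]1C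
F12 | step 18 | (3S,4R,5S)-4-ethenyl-5-(hydroxymethyl)-3-[(1S,2R,4aS)-1,2,5,5-tetramethyl-1,2,3,4,4a,5,6,7-octahydronaphthalen-2-yl]oxolan-2-one | O=C1O[C@H](CO)[C@H](C=C)[C@H]1[C@]2(C)CC[C@@H]3C(=CCCC3(C)C)[C@H]2C
F13 | step 24 | [(2R,3R,4R)-5-hydroxy-2-(methoxycarbonyl)-4-[(1S,2R,4aS)-1,2,5,5-tetramethyl-1,2,3,4,4a,5,6,7-octahydronaphthalen-2-yl]oxolan-3-yl]acetic acid (both anomers) | OC1O[C@@H](C(=O)OC)[C@H](CC(=O)O)[C@@H]1[C@]2(C)CC[C@@H]3C(=CCCC3(C)C)[C@H]2C
A1 | alternative 1 | (2R,3S)-3-{2-[tert-butyl(diphenyl)silyl]oxyethyl}-2-[(1S,2R,4aS)-1,2,5,5-tetramethyl-1,2,3,4,4a,5,6,7-octahydronaphthalen-2-yl]pent-4-enoic acid | OC(=O)[C@H]([C@H](C=C)CCO[Si](c1ccccc1)(c1ccccc1)C(C)(C)C)[C@]2(C)CC[C@@H]3C(=CCCC3(C)C)[C@H]2C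
A2 | alternative 1 | (3R,4R,5R)-4-{2-[tert-butyl(diphenyl)silyl]oxyethyl}-5-(iodomethyl)-3-[(1S,2R,4aS)-1,2,5,5-tetramethyl-1,2,3,4,4a,5,6,7-octahydronaphthalen-2-yl]oxolan-2-one | O=C1O[C@@H](CI)[C@H](CCO[Si](c4ccccc4)(c5ccccc5)C(C)(C)C)[C@@H]1[C@]2(C)CC[C@@H]3C(=CCCC3(C)C)[C@H]2C
A3 | alternative 2 | (2S,3R)-3-({[tert-butyl(dimethyl)silyl]oxy}methyl)-2,3-dimethylcyclohexan-1-one | C[C@@H]1C(=O)CCC[C@@]1(C)CO[Si](C)(C)C(C)(C)C
A4 | alternative 2 | (4aS,7R,8R)-7-({[tert-butyl(dimethyl)silyl]oxy}methyl)-4,4,7,8-tetramethyl-4,4a,5,6,7,8-hexahydronaphthalen-2(3H)-one | CC(C)(C)[Si](C)(C)OC[C@]1(C)CC[C@@H]2C(=CC(=O)CC2(C)C)[C@H]1C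
A5 | alternative 3 | (3R,4R)-3-({[tert-butyl(dimethyl)silyl]oxy}methyl)-4-(3,3-dimethylcyclohex-1-en-1-yl)-3-methylpentanal | O=CC[C@@](C)(CO[Si](C)(C)C(C)(C)C)[C@H](C)C1=CC(C)(C)CCC1
A6 | alternative 3 | (1R,2R,4R,4aS)-2-({[tert-butyl(dimethyl)silyl]oxy}methyl)-1,2,5,5-tetramethyl-1,2,3,4,4a,5,6,7-octahydronaphthalen-4-ol | CC(C)(C)[Si](C)(C)OC[C@]1(C)C[C@@H](O)[C@@H]2C(=CCCC2(C)C)[C@H]1C
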